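**Plan**
- Ring A is numbered C1 (CO2H), C2 (OMe), C3 (prenyl), C4 (OH), C5 (prenyl), C6 (arylethyl). C3–C4–C5 with both prenyl groups is a latent symmetric ketone, C6–C1–C2 with the carboxyl is a latent alkylidene malonate, and the 1,3-related oxygens at C2 and C4 are a latent cyclohexane-1,3-dione.
- Retrosynthesis: remove the O-methyl group and three O-allyl groups, lower ring A by one oxidation level (C1–C6 saturated), then cut C2–C3 (Claisen) and C5–C6 (Michael).
- Forward: the diprenyl ketone comes from dimethyl acetonedicarboxylate and prenyl bromide in two steps; the allyl-protected alkylidene malonate comes from phloretic acid and diallyl malonate in three steps.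
- A one-pot Michael–Claisen annulation joins the two and closes ring A, the only ring made. Dianion selenenylation and selenoxide elimination aromatize it. O4 is then allylated, O2 methylated, and one zerovalent-palladium step removes all three allyl groups.
- Stereochemistry: the target is achiral. The three ring stereocentres from the annulation are racemic, should settle all-trans under equilibration, and are destroyed on aromatization.

Key step: step 6

Assumption: allyl is used for the ester and for both phenol protections, so that one neutral deallylation frees the acid and the phenols without acid or strong base near the prenylated phenol. The hydroxy-dione compounds are drawn as one enol tautomer and as one enantiomer of the racemate.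

**Route**

Step 1
Reactants: 1 dimethyl 3-oxopentanedioate (dimethyl 1,3-acetonedicarboxylate); 2 1-bromo-3-methylbut-2-ene (prenyl bromide)
Product: 3 dimethyl 2,4-bis(3-methylbut-2-enyl)-3-oxopentanedioate (diastereomer mixture)
Conditions: K2CO3 (2.5 equiv), 2 (2.1 equiv), acetone, reflux
Reagents that add atoms: none
Why: Double C-alkylation of a beta-keto ester enolate, in which the monoalkylated intermediate should be deprotonated at the unsubstituted, more acidic alpha' methylene so that the second prenyl group enters at C4 and not geminally; the diastereomer mixture is irrelevant because both stereocentres vanish in step 2.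

Step 2
Reactants: 3 dimethyl 2,4-bis(3-methylbut-2-enyl)-3-oxopentanedioate
Product: 4 2,10-dimethylundeca-2,9-dien-6-one
Conditions: LiCl (3 equiv), H2O (4 equiv), DMSO, 150 °C
Reagents that add atoms: none
Why: Twofold Krapcho dealkoxycarbonylation of a beta-keto methyl ester proceeds under neutral conditions, so the acid-sensitive trisubstituted alkenes should survive.

Step 3
Reactants: 5 3-(4-hydroxyphenyl)propanoic acid (phloretic acid)
Product: 6 prop-2-enyl 3-[4-(prop-2-enyloxy)phenyl]propanoate
Conditions: allyl bromide (2.4 equiv), K2CO3 (3 equiv), DMF, rt to 50 °C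
Reagents that add atoms: allyl bromide, C=CCBr
Why: Williamson O-alkylation of the phenoxide and of the carboxylate in a polar aprotic solvent should allylate both oxygens in one operation.

Step 4
Reactants: 6 prop-2-enyl 3-[4-(prop-2-enyloxy)phenyl]propanoate
Product: 7 3-[4-(prop-2-enyloxy)phenyl]propanal
Conditions: iBu2AlH (1.1 equiv), CH2Cl2, −78 °C; MeOH, then aqueous potassium sodium tartrate
Reagents that add atoms: none
Why: Partial hydride reduction of an ester stops at the aldehyde because the aluminium hemiacetal is stable at −78 °C and collapses only on work-up, while the aryl allyl ether is inert.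

Step 5
Reactants: 7 3-[4-(prop-2-enyloxy)phenyl]propanal; 8 bis(prop-2-enyl) propanedioate (diallyl malonate)
Product: 9 bis(prop-2-enyl) 2-{3-[4-(prop-2-enyloxy)phenyl]propylidene}propanedioate
Conditions: piperidine (10 mol %), AcOH (10 mol %), toluene, reflux, Dean–Stark trap
Reagents that add atoms: none
Why: Knoevenagel condensation of an aliphatic aldehyde with a malonate is driven by azeotropic removal of water and should give the conjugated alkylidene malonate, which is symmetric at the acceptor carbon and so has no alkene geometry to control.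

Step 6
Reactants: 4 2,10-dimethylundeca-2,9-dien-6-one; 9 bis(prop-2-enyl) 2-{3-[4-(prop-2-enyloxy)phenyl]propylidene}propanedioate
Product: 12 prop-2-enyl 2-hydroxy-3,5-bis(3-methylbut-2-enyl)-4-oxo-6-{2-[4-(prop-2-enyloxy)phenyl]ethyl}cyclohex-2-ene-1-carboxylate (racemic; all-trans), via lithium enolate 10 (not isolated), via Michael adduct 11 (not isolated)
Conditions: 4 (1.1 equiv), LiN(iPr)2 (1.05 equiv), THF, −78 °C; 9, −78 to −40 °C; then NaOCH2CH=CH2 (1.5 equiv, freshly made from NaH in allyl alcohol), 0 to 40 °C; cold aqueous HCl to pH 3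
Reagents that add atoms: none
Why: The preformed lithium enolate 10 adds in conjugate fashion to the doubly activated alkene of 9 to forge C5–C6 and give the malonate enolate 11; in allyloxide/allyl alcohol a proton shuttle then exposes the enolate at the second alpha carbon of the ketone, which attacks one allyl ester carbonyl to forge C2–C3 with loss of allyloxide, and the product leaves all equilibria as its stabilized 1,3-dione enolate. The closest known reaction type is the one-pot Michael–Claisen (Michael–Dieckmann) annulation that gives 4-alkoxycarbonylcyclohexane-1,3-diones from enolates and alkylidene malonates or from malonates and enones. Ring A closes by a 6-(enolendo)-exo-trig acyl substitution. The three new stereocentres C1, C5 and C6 are formed racemic and under thermodynamic control, since C1 and C5 can epimerize in the alkoxide medium and should settle in the all-equatorial trans,trans arrangement; all three are erased in steps 7 and 8. The step needs 1,4-addition to win over 1,2-addition and over gamma-deprotonation of 9, and C-acylation to win over O-acylation: a preformed enolate with no excess amide base meeting a doubly activated, beta-monosubstituted acceptor at −78 °C secures the first, and the protic alkoxide stage with the dione-enolate sink secures the second. The matching allyloxide prevents ester scrambling, and the symmetry of 4 removes any regiochemical question.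

Step 7
Reactants: 12 prop-2-enyl 2-hydroxy-3,5-bis(3-methylbut-2-enyl)-4-oxo-6-{2-[4-(prop-2-enyloxy)phenyl]ethyl}cyclohex-2-ene-1-carboxylate
Product: 14 prop-2-enyl 2-hydroxy-3,5-bis(3-methylbut-2-enyl)-4-oxo-1-(phenylselanyl)-6-{2-[4-(prop-2-enyloxy)phenyl]ethyl}cyclohex-2-ene-1-carboxylate (racemic; selenium cis to H6), via dilithium dianion 13 (not isolated)
Conditions: LiN(iPr)2 (2.2 equiv), THF, −78 °C; PhSeBr (1.05 equiv), −78 °C; dilute aqueous HCl
Reagents that add atoms: benzeneselenenyl bromide, Br[Se]c1ccccc1
Why: Alpha-selenenylation of an ester enolate carried out on a dianion, in which the second equivalent of base removes H1 between the ester and the C2 carbonyl and this last-formed, most nucleophilic carbon should capture the selenium electrophile from the face opposite the C6 side chain, which places selenium cis to H6 as the later syn elimination requires; holding the dianion at −78 °C avoids [3,3] rearrangement of the allyl ester enolate.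

Step 8
Reactants: 14 prop-2-enyl 2-hydroxy-3,5-bis(3-methylbut-2-enyl)-4-oxo-1-(phenylselanyl)-6-{2-[4-(prop-2-enyloxy)phenyl]ethyl}cyclohex-2-ene-1-carboxylate
Product: 16 prop-2-enyl 2,4-dihydroxy-3,5-bis(3-methylbut-2-enyl)-6-{2-[4-(prop-2-enyloxy)phenyl]ethyl}benzoate, via selenoxide 15 (not isolated)
Conditions: mCPBA (1.0 equiv), CH2Cl2, −78 °C; then iPr2NH (3 equiv), −78 °C to rt
Reagents that add atoms: none
Why: Selenoxide syn elimination can only take H6, the single hydrogen beta to selenium, and the resulting cyclohexadienone should tautomerize at once to the aromatic resorcylate; one equivalent of peracid at −78 °C oxidizes selenium far faster than any alkene, and the amine intercepts the selenenic acid before it can add to the prenyl or allyl groups.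

Step 9
Reactants: 16 prop-2-enyl 2,4-dihydroxy-3,5-bis(3-methylbut-2-enyl)-6-{2-[4-(prop-2-enyloxy)phenyl]ethyl}benzoate
Product: 17 prop-2-enyl 2-hydroxy-3,5-bis(3-methylbut-2-enyl)-4-(prop-2-enyloxy)-6-{2-[4-(prop-2-enyloxy)phenyl]ethyl}benzoate
Conditions: allyl bromide (1.1 equiv), K2CO3 (1.5 equiv), acetone, rt to 40 °C
Reagents that add atoms: allyl bromide, C=CCBr
Why: Site-selective Williamson etherification, in which the C4 hydroxyl para to the ester is the more acidic and is free, whereas the C2 hydroxyl is held in a hydrogen bond to the ester carbonyl; the aprotic medium with a potassium counter-ion favours O- over C-allylation of the fully substituted ring.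

Step 10
Reactants: 17 prop-2-enyl 2-hydroxy-3,5-bis(3-methylbut-2-enyl)-4-(prop-2-enyloxy)-6-{2-[4-(prop-2-enyloxy)phenyl]ethyl}benzoate
Product: 18 prop-2-enyl 2-methoxy-3,5-bis(3-methylbut-2-enyl)-4-(prop-2-enyloxy)-6-{2-[4-(prop-2-enyloxy)phenyl]ethyl}benzoate
Conditions: MeI (5 equiv), K2CO3 (3 equiv), DMF, 50 °C
Reagents that add atoms: iodomethane, CI
Why: Williamson O-methylation of the chelated salicylate hydroxyl under more forcing conditions should be clean because it is the only acidic site left in the molecule.

Step 11
Reactants: 18 prop-2-enyl 2-methoxy-3,5-bis(3-methylbut-2-enyl)-4-(prop-2-enyloxy)-6-{2-[4-(prop-2-enyloxy)phenyl]ethyl}benzoate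
Product: 19 4-hydroxy-6-[2-(4-hydroxyphenyl)ethyl]-2-methoxy-3,5-bis(3-methylbut-2-enyl)benzoic acid (CNP0254933.0)
Conditions: Pd(PPh3)4 (5 mol %), morpholine (10 equiv), THF, rt; then cold aqueous citric acid to pH 4
Reagents that add atoms: none
Why: Tsuji–Trost deallylation, in which zerovalent palladium ionizes the allyl ester and both aryl allyl ethers to pi-allyl complexes that morpholine captures, while the C-bound prenyl groups carry no leaving group and the neutral conditions avoid chroman formation and decarboxylation.

**Compound list**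

1 | dimethyl 3-oxopentanedioate | COC(=O)CC(=O)CC(=O)OC | starting material
2 | 1-bromo-3-methylbut-2-ene (prenyl bromide) | CC(C)=CCBr | starting material
3 | dimethyl 2,4-bis(3-methylbut-2-enyl)-3-oxopentanedioate (diastereomer mixture) | COC(=O)C(CC=C(C)C)C(=O)C(CC=C(C)C)C(=O)OC | intermediate
4 | 2,10-dimethylundeca-2,9-dien-6-one | CC(C)=CCCC(=O)CCC=C(C)C | intermediate
5 | 3-(4-hydroxyphenyl)propanoic acid | OC(=O)CCc1ccc(O)cc1 | starting material
6 | prop-2-enyl 3-[4-(prop-2-enyloxy)phenyl]propanoate | C=CCOC(=O)CCc1ccc(OCC=C)cc1 | intermediate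
7 | 3-[4-(prop-2-enyloxy)phenyl]propanal | O=CCCc1ccc(OCC=C)cc1 | intermediate
8 | bis(prop-2-enyl) propanedioate (diallyl malonate) | C=CCOC(=O)CC(=O)OCC=C | starting material
9 | bis(prop-2-enyl) 2-{3-[4-(prop-2-enyloxy)phenyl]propylidene}propanedioate | C=CCOC(=O)C(=CCCc1ccc(OCC=C)cc1)C(=O)OCC=C | intermediate
10 | lithium 2,10-dimethylundeca-2,5,9-trien-6-olate (enolate of 4; alkene geometry not defined) | [Li+].CC(C)=CCC=C([O-])CCC=C(C)C | intermediate (not isolated)
11 | lithium enolate of bis(prop-2-enyl) 2-{9-methyl-4-(3-methylbut-2-enyl)-5-oxo-1-[4-(prop-2-enyloxy)phenyl]dec-8-en-3-yl}propanedioate (diastereomer mixture) | [Li+].C=CCOC([O-])=C(C(=O)OCC=C)C(CCc1ccc(OCC=C)cc1)C(CC=C(C)C)C(=O)CCC=C(C)C | intermediate (not isolated)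
12 | prop-2-enyl 2-hydroxy-3,5-bis(3-methylbut-2-enyl)-4-oxo-6-{2-[4-(prop-2-enyloxy)phenyl]ethyl}cyclohex-2-ene-1-carboxylate (racemic; 1,6-trans, 5,6-trans) | C=CCOC(=O)[C@@H]1[C@@H](CCc2ccc(OCC=C)cc2)[C@H](CC=C(C)C)C(=O)C(CC=C(C)C)=C1O | intermediate
13 | dilithium dianion of 12 (ester enolate at C1 plus dione enolate; racemic) | [Li+].[Li+].C=CCOC([O-])=C1C(=O)C(CC=C(C)C)=C([O-])[C@@H](CC=C(C)C)[C@@H]1CCc1ccc(OCC=C)cc1 | intermediate (not isolated)
14 | prop-2-enyl 2-hydroxy-3,5-bis(3-methylbut-2-enyl)-4-oxo-1-(phenylselanyl)-6-{2-[4-(prop-2-enyloxy)phenyl]ethyl}cyclohex-2-ene-1-carboxylate (racemic; Se cis to H6, 5,6-trans) | C=CCOC(=O)[C@@]1([Se]c2ccccc2)[C@@H](CCc2ccc(OCC=C)cc2)[C@H](CC=C(C)C)C(=O)C(CC=C(C)C)=C1O | intermediate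
15 | selenoxide of 14 (racemic; configuration at selenium not defined) | C=CCOC(=O)[C@@]1([Se](=O)c2ccccc2)[C@@H](CCc2ccc(OCC=C)cc2)[C@H](CC=C(C)C)C(=O)C(CC=C(C)C)=C1O | intermediate (not isolated)
16 | prop-2-enyl 2,4-dihydroxy-3,5-bis(3-methylbut-2-enyl)-6-{2-[4-(prop-2-enyloxy)phenyl]ethyl}benzoate | C=CCOC(=O)c1c(O)c(CC=C(C)C)c(O)c(CC=C(C)C)c1CCc1ccc(OCC=C)cc1 | intermediate
17 | prop-2-enyl 2-hydroxy-3,5-bis(3-methylbut-2-enyl)-4-(prop-2-enyloxy)-6-{2-[4-(prop-2-enyloxy)phenyl]ethyl}benzoate | C=CCOC(=O)c1c(O)c(CC=C(C)C)c(OCC=C)c(CC=C(C)C)c1CCc1ccc(OCC=C)cc1 | intermediate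
18 | prop-2-enyl 2-methoxy-3,5-bis(3-methylbut-2-enyl)-4-(prop-2-enyloxy)-6-{2-[4-(prop-2-enyloxy)phenyl]ethyl}benzoate | C=CCOC(=O)c1c(OC)c(CC=C(C)C)c(OCC=C)c(CC=C(C)C)c1CCc1ccc(OCC=C)cc1 | intermediate
19 | 4-hydroxy-6-[2-(4-hydroxyphenyl)ethyl]-2-methoxy-3,5-bis(3-methylbut-2-enyl)benzoic acid (achiral) | COc1c(CC=C(C)C)c(O)c(CC=C(C)C)c(CCc2ccc(O)cc2)c1C(=O)O | target

**Step count**

Total steps: 11. Longest linear sequence: 9 steps (steps 3 to 11, from 5 to 19).

**Steps most likely to fail**

Step 6. The basic ketone enolate may take a gamma proton from 9 and deconjugate the acceptor, or add 1,2 to an ester. At the alkoxide stage the adduct may revert by retro-Michael fragmentation or close through oxygen. The fallback sets out from 4 and 9 and returns at 12.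
- Ketone 4 is converted with LiN(iPr)2 and TMSCl (THF, −78 °C) into the silyl enol ether trimethyl[(2,10-dimethylundeca-2,5,9-trien-6-yl)oxy]silane F1.
- F1 is added to 9 in a Mukaiyama–Michael reaction (TiCl4, CH2Cl2, −78 °C). No basic species is present, so gamma-deprotonation cannot compete.
- Aqueous work-up should give the neutral keto malonate bis(prop-2-enyl) 2-{9-methyl-4-(3-methylbut-2-enyl)-5-oxo-1-[4-(prop-2-enyloxy)phenyl]dec-8-en-3-yl}propanedioate F2.
- F2 is isolated and closed in a separate Dieckmann-type Claisen condensation with NaOCH2CH=CH2 in allyl alcohol to give 12.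

Step 7. Selenium may be delivered to the central dione carbon C3 instead of C1, the allyl ester enolate may rearrange on warming, or the selenium electrophile may add to the alkenes. Any of these would block the later elimination toward C6. The fallback sets out from 12 and returns at 16, bypassing steps 7 and 8.
- 12 is silylated on both oxygens (TMSCl, Et3N, DMF) to the conjugated diene prop-2-enyl 3,5-bis(3-methylbut-2-enyl)-6-{2-[4-(prop-2-enyloxy)phenyl]ethyl}-2,4-bis(trimethylsilyloxy)cyclohexa-1,3-diene-1-carboxylate F3.
- F3 is dehydrogenated with DDQ (benzene, rt) to the aromatic bis-silyl ether prop-2-enyl 3,5-bis(3-methylbut-2-enyl)-6-{2-[4-(prop-2-enyloxy)phenyl]ethyl}-2,4-bis(trimethylsilyloxy)benzoate F4. The phenols stay masked while the oxidant is present.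
- Mild aqueous acid work-up hydrolyses F4 to 16.

Step 1. The second prenylation may go geminally at C2, on oxygen, or a third time, and this would erode the supply of the symmetric ketone. The fallback sets out from 2 and returns at 4, bypassing steps 1 and 2; each carbon–carbon bond is made at a defined site.
- The dianion of commercial methyl acetoacetate (NaH, then n-BuLi, THF, 0 °C) is alkylated with 2 at its terminal carbon to give methyl 7-methyl-3-oxooct-6-enoate F5.
- F5 is alkylated with 2 at the central carbon (K2CO3, acetone) to give methyl 7-methyl-2-(3-methylbut-2-enyl)-3-oxooct-6-enoate F6.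
- Krapcho dealkoxycarbonylation of F6 (LiCl, wet DMSO, 150 °C) delivers 4.

**Further compounds**

F1 | step 6 | trimethyl[(2,10-dimethylundeca-2,5,9-trien-6-yl)oxy]silane (alkene geometry not defined) | CC(C)=CCC=C(O[Si](C)(C)C)CCC=C(C)C
F2 | step 6 | bis(prop-2-enyl) 2-{9-methyl-4-(3-methylbut-2-enyl)-5-oxo-1-[4-(prop-2-enyloxy)phenyl]dec-8-en-3-yl}propanedioate (diastereomer mixture) | C=CCOC(=O)C(C(=O)OCC=C)C(CCc1ccc(OCC=C)cc1)C(CC=C(C)C)C(=O)CCC=C(C)C
F3 | step 7 | prop-2-enyl 3,5-bis(3-methylbut-2-enyl)-6-{2-[4-(prop-2-enyloxy)phenyl]ethyl}-2,4-bis(trimethylsilyloxy)cyclohexa-1,3-diene-1-carboxylate (racemic; 5,6-trans) | C=CCOC(=O)C1=C(O[Si](C)(C)C)C(CC=C(C)C)=C(O[Si](C)(C)C)[C@@H](CC=C(C)C)[C@@H]1CCc1ccc(OCC=C)cc1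
F4 | step 7 | prop-2-enyl 3,5-bis(3-methylbut-2-enyl)-6-{2-[4-(prop-2-enyloxy)phenyl]ethyl}-2,4-bis(trimethylsilyloxy)benzoate | C=CCOC(=O)c1c(O[Si](C)(C)C)c(CC=C(C)C)c(O[Si](C)(C)C)c(CC=C(C)C)c1CCc1ccc(OCC=C)cc1
F5 | step 1 | methyl 7-methyl-3-oxooct-6-enoate | COC(=O)CC(=O)CCC=C(C)C
F6 | step 1 | methyl 7-methyl-2-(3-methylbut-2-enyl)-3-oxooct-6-enoate (racemic) | COC(=O)C(CC=C(C)C)C(=O)CCC=C(C)C
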